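## The problem

CNP0191741.1 (19) is a methylene-bridged pair of isobutyryl phloroglucinol units: ring A is a fully substituted aromatic acylphloroglucinol carrying a prenyl group, and ring B is its dearomatized counterpart, an enolized cyclohexane-1,3,5-trione. Ring B is numbered here from its quaternary carbon: C1 bears a prenyl and an isobutyryl group, C2, C4 and C6 bear oxygen, C3 bears a methyl group and C5 the CH2 bridge to ring A. C1 is the only stereocentre, and it is stereogenic solely because C3 carries methyl while C5 carries the bridge. Nothing else in the molecule can control it, so it must be set by a reagent while the two flanks of C1 are distinguishable, and then kept. C1 has three acyl-type neighbours, so nucleophiles can strip the isobutyryl group with aromatization as driving force, and β-hydroxy ketones next to C1 can undergo retro-aldol cleavage. The prenyl groups cyclize onto ortho hydroxyls in acid. Dearomative prenylation of an acylphloroglucinol is no answer, because alkylation goes to the ring CH positions and not to the acyl-bearing carbon. The enabling feature is that C1 with its isobutyryl group is the ipso carbon of isobutyrophenone (1): Birch reductive alkylation prenylates exactly this carbon, and in the derived dienone 5 the two β-carbons (future C2 and C6) are enantiotopic and both still lack oxygen. A catalyst that delivers a heteroatom to one of them therefore fixes C1 and begins the oxygenation of ring B in one event.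

## Retrosynthesis

**Bridge.** Target 19 is cut between the bridge CH2 and C5 of ring B, giving trione 12 and aminomethyl phenol 17, a stored form of ortho-quinone methide 18. The neighbouring cut, between the CH2 and ring A, would make ring B the electrophile and ring A the nucleophile; it is kept as a reserve. The chosen cut uses ring B at its only unsubstituted, doubly activated carbon and puts the union last, so the fragile triacyl carbon C1 meets one intermolecular reaction only. Each half has about half the atoms of 19, and 12 holds the stereocentre. The forward step must alkylate C5 rather than C3 or oxygen, without deacylating C1.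

**Ring A.** Phenol 17 goes back by loss of the aminomethyl group to prenyl acylphloroglucinol 16, by loss of prenyl to 15, and by a Friedel–Crafts cut to phloroglucinol (13) and isobutyryl chloride (14), with prenyl bromide (2) as the prenyl source. The acyl group comes first because it deactivates the ring and leaves two equivalent positions. The reactive aminomethyl handle comes last. These are standard operations on cheap materials; the only demand is mono-C-prenylation.

**Oxidation level of ring B.** The enolic oxygens at C2 and C6 of 12 are traced to the carbinols of diol 11, and these to the two carbon–boron bonds of bis-boronate 10. An epoxide or a free hydroxyl carried through several steps would be the alternative. Boronates are preferred because they keep both oxygens masked until no enone remains. A free C6 hydroxyl beside an enone and the quaternary carbon is the arrangement most prone to retro-aldol loss of C1. The forward steps are two oxidations without strong base.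

**C2–B bond.** Bis-boronate 10 is cut at C2–B to enone 9 and diboron 6. Both new CH centres later become sp2, so the reaction carries no stereochemical demand; it only has to reach a hindered β-carbon.

**C3 methyl.** Enone 9 is cut at the C3–CH3 bond through iodide 8 to boryl enone 7. This must precede the key disconnection in the retrosynthetic sense. Without the methyl group the flanks of C1 would become identical once C6 reaches the ketone level. In 7 one flank is a boryl-substituted CH–CH2 and the other an enone, so C3 is addressed unambiguously. The forward reactions must leave the alkyl boronate alone.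

**Key cut, C6–B.** Boryl enone 7 is cut at the C6–B bond to achiral dienone 5 and diboron 6, removing both stereocentres. The rival cut at C1–prenyl would require enantioselective alkylation of a carbon flanked by three carbonyls, for which there is no good solution. A direct C6–O cut would create the labile β-oxy ketone at once. The forward reaction must choose one of two enantiotopic β-carbons, stop after one addition and spare the acyl group.

**Dienone.** The ring carbonyl of 5 goes back to the doubly allylic CH2 of diene 4. Diene 4 is cut at the C1–prenyl bond to isobutyrophenone (1) and prenyl bromide (2). Dissolving-metal reduction places the enolate on the ipso carbon, so this cut needs no directing group and reaches commercial materials in two steps.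

## Roads not taken

**Alternative 1:** Ring B is cut across C1–C2 and C5–C6 into 2-prenylacrolein A1 and 1-dimethylamino-3-silyloxybutadiene A2. The forward key step is a Diels–Alder reaction under a chiral salen complex of trivalent chromium, which after acidic work-up gives formyl enone A3.
- Merits: ring and quaternary centre arise together; α-substituted acroleins are a proven substrate class for this catalysis; the enantioselectivity does not depend on telling prenyl from an acyl group on a ring face. In confidence of enantiocontrol this road is better than the chosen one.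
- Weak points: A3 carries oxygen only at C4 and one flank is a saturated CH2–CH2. The aldehyde must become the isobutyryl ketone beside an enone. The methyl group must be placed before the saturated flank is dehydrogenated, or the intermediate becomes achiral. A1 itself has to be made.
- Comparison: several steps longer for ring B. The chosen plan sets against it that prenyl and isobutyryl are in place from step 1 and both flanks of C1 start at the enone level.

**Alternative 2:** The C1–C6 bond is cut. Racemic β-keto ester A4 adds to ethyl vinyl ketone A5 under a cationic BINAP aqua complex of divalent palladium to give Michael adduct A6; a Dieckmann closure would then give dione A7.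
- Merits: acyclic, cheap building blocks; the C3 methyl and two of the three ring oxygens come with the components, so no cross-coupling is needed. In this respect it is better than the chosen plan.
- Weak points: the nucleophile is very hindered (α-prenyl, isobutyryl ketone, tert-butyl ester). The ethyl ketone enolate can add to the isobutyryl ketone instead of the poor tert-butyl ester acceptor. A7 has a bare CH2 at C6 next to the quaternary carbon, so dehydrogenation and β-oxygenation are still required.
- Comparison: the chosen key step installs exactly this missing C6 heteroatom while it sets C1.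

**Alternative 3:** The bond from C1 to the allyl group is cut. Heating pyrone ether A8, made from an enantiopure secondary allylic alcohol, should give Claisen product A9 with transfer of chirality to the quaternary carbon.
- Merits: no chiral catalyst; every ring oxygen, the C3 methyl as an ethyl group and the C5 CH2 are already present. In oxidation-state economy it is clearly the best of the four.
- Weak points: the rearrangement ends on an acyl-bearing carbon, gives a non-enolizable tricarbonyl and may revert. A9 carries a crotyl group that must be exchanged for prenyl by cross-metathesis. Converting the lactone into the carbocycle exposes a triacyl carbon to strong base, with deacylation or decarboxylation as likely outcomes.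
- Comparison: the chosen plan pays with four oxidation-state steps but keeps each of them on well-known ground and never treats the finished C1 with strong base.

Key step: step 3

Assumption: in step 3 the copper boryl is taken to add on the ring face opposite the isobutyryl group, as drawn in 7, and the Ph-BPE enantiomer is chosen to deliver the drawn configuration. If the first run gives the other facial preference, the ligand is still chosen to supply the same quaternary configuration, and the later steps are unchanged because the boron-bearing carbon ends as an sp2 carbon.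

Remark: locants in compound names follow nomenclature rules; the quaternary carbon (C1 of ring B) is C4 in the names of 5 to 12.

## Route

Step 1
Reactants: 1 isobutyrophenone (2-methyl-1-phenylpropan-1-one); 2 prenyl bromide (1-bromo-3-methylbut-2-ene)
Product: 4 2-methyl-1-[1-(3-methylbut-2-en-1-yl)cyclohexa-2,5-dien-1-yl]propan-1-one, via potassium dienolate 3 (not isolated)
Conditions: K (2.2 equiv), t-BuOH (1.0 equiv), NH3(l)/THF, −78 °C; LiBr; then 2, −78 °C; NH4Cl quench
Reagents that add atoms: none
Why: Birch reductive alkylation of an aryl ketone: two-electron reduction and protonation at the para carbon by tert-butanol give cross-conjugated dienolate 3, which is C-alkylated at the ipso carbon by the allylic bromide. At −78 °C with one equivalent of proton donor the side-chain carbonyl should be retained, and the lithium counter-ion from LiBr curbs proton exchange and dialkylation.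

Step 2
Reactants: 4 2-methyl-1-[1-(3-methylbut-2-en-1-yl)cyclohexa-2,5-dien-1-yl]propan-1-one
Product: 5 4-(2-methylpropanoyl)-4-(3-methylbut-2-en-1-yl)cyclohexa-2,5-dien-1-one (achiral)
Conditions: CrO3 (excess), 3,5-dimethylpyrazole, CH2Cl2, −20 °C
Reagents that add atoms: chromium trioxide, O=[Cr](=O)=O
Why: Allylic oxidation with the CrO3–3,5-dimethylpyrazole complex: the ring CH2 is doubly allylic and far more reactive than the allylic positions of the prenyl chain. The quaternary carbon rules out aromatization, so the cross-conjugated dienone is the expected product.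

Step 3
Reactants: 5 4-(2-methylpropanoyl)-4-(3-methylbut-2-en-1-yl)cyclohexa-2,5-dien-1-one; 6 bis(pinacolato)diboron
Product: 7 (4R,5S)-4-(2-methylpropanoyl)-4-(3-methylbut-2-en-1-yl)-5-(4,4,5,5-tetramethyl-1,3,2-dioxaborolan-2-yl)cyclohex-2-en-1-one (boron trans to isobutyryl)
Conditions: CuCl (5 mol %, monovalent copper), Ph-BPE (6 mol %, enantiomer chosen for (4R,5S)-7), NaOtBu (5 mol %), 6 (1.05 equiv), MeOH (2 equiv), THF, −20 °C; chromatography to a single diastereomer
Reagents that add atoms: none
Why: CuCl, NaOtBu and the bisphosphine give a chiral copper alkoxide that undergoes σ-bond metathesis with 6 to a phosphine copper boryl. The boryl adds syn across one enone C=C of 5 with boron on the β-carbon, and methanol protonates the copper enolate to release 7 and a copper methoxide that re-enters the cycle. The closest known reaction type is the copper-catalysed enantioselective conjugate borylation that desymmetrizes 4,4-disubstituted cyclohexa-2,5-dienones; no ring is closed. The boron-bearing carbon (C5 in the name) is set by the ligand, which selects the enantioface of the alkene it binds. The quaternary carbon (C4 in the name) is set by which enantiotopic alkene reacts, that is, by this enantioface choice combined with approach opposite the isobutyryl group, whose trigonal carbon cannot turn both its oxygen and its isopropyl branch away from the β-carbons whereas the prenyl CH2 can. The step needs selection between enantiotopic β-carbons, a single addition and 1,4- over 1,2-addition; in 7 the catalyst-preferred face of the remaining enone lies under the isobutyryl group, so a second addition should be slow, while the enantiomer and the C4 epimer present that face openly and should be consumed further. The soft copper boryl and the hindered side-chain ketone favour conjugate addition, and alkoxide is limited to the copper loading so that the acyl group is not cleaved. Any diastereomer with boron cis to isobutyryl carries the opposite quaternary configuration and is removed here, before the boron-bearing carbon loses its stereochemistry.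

Step 4
Reactants: 7 (4R,5S)-4-(2-methylpropanoyl)-4-(3-methylbut-2-en-1-yl)-5-(4,4,5,5-tetramethyl-1,3,2-dioxaborolan-2-yl)cyclohex-2-en-1-one
Product: 8 (4R,5S)-2-iodo-4-(2-methylpropanoyl)-4-(3-methylbut-2-en-1-yl)-5-(4,4,5,5-tetramethyl-1,3,2-dioxaborolan-2-yl)cyclohex-2-en-1-one
Conditions: I2 (2 equiv), pyridine, DMAP (0.2 equiv), CH2Cl2, 0 °C → rt
Reagents that add atoms: iodine, [I][I]
Why: α-Iodination of an enone by the Johnson procedure (conjugate addition of the pyridine base, iodination of the enolate, elimination). Only the conjugated C=C reacts; the saturated α-CH2, the pinacol boronate and the prenyl alkene should be inert.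

Step 5
Reactants: 8 (4R,5S)-2-iodo-4-(2-methylpropanoyl)-4-(3-methylbut-2-en-1-yl)-5-(4,4,5,5-tetramethyl-1,3,2-dioxaborolan-2-yl)cyclohex-2-en-1-one
Product: 9 (4R,5S)-2-methyl-4-(2-methylpropanoyl)-4-(3-methylbut-2-en-1-yl)-5-(4,4,5,5-tetramethyl-1,3,2-dioxaborolan-2-yl)cyclohex-2-en-1-one
Conditions: MeB(OH)2 (2 equiv), Pd(dppf)Cl2 (5 mol %, divalent palladium), K3PO4, THF/H2O (10:1), 60 °C
Reagents that add atoms: methylboronic acid, CB(O)O
Why: Suzuki–Miyaura cross-coupling of an α-iodoenone with methylboronic acid; the secondary alkyl pinacol boronate does not transmetalate under these conditions and serves as a protected C6 hydroxyl. With methyl on the former enone α-carbon the two flanks of the quaternary carbon are constitutionally different from here on.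

Step 6
Reactants: 9 (4R,5S)-2-methyl-4-(2-methylpropanoyl)-4-(3-methylbut-2-en-1-yl)-5-(4,4,5,5-tetramethyl-1,3,2-dioxaborolan-2-yl)cyclohex-2-en-1-one; 6 bis(pinacolato)diboron
Product: 10 (4R,5S)-2-methyl-4-(2-methylpropanoyl)-4-(3-methylbut-2-en-1-yl)-3,5-bis(4,4,5,5-tetramethyl-1,3,2-dioxaborolan-2-yl)cyclohexan-1-one (epimers at C2 and C3, both centres later sp2)
Conditions: CuCl (10 mol %), Xantphos (10 mol %), NaOtBu (10 mol %), 6 (1.5 equiv), MeOH (2 equiv), THF, rt
Reagents that add atoms: none
Why: Copper-catalysed conjugate borylation of an α-substituted cyclic enone with an achiral, highly active Xantphos copper boryl; the face of attack and the configuration at the methyl-bearing carbon are immaterial. Keeping both oxygens masked as boronates avoids a free β-hydroxyl next to the quaternary carbon while an enone is still present, which would invite retro-aldol cleavage.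

Step 7
Reactants: 10 (4R,5S)-2-methyl-4-(2-methylpropanoyl)-4-(3-methylbut-2-en-1-yl)-3,5-bis(4,4,5,5-tetramethyl-1,3,2-dioxaborolan-2-yl)cyclohexan-1-one
Product: 11 (4R,5S)-3,5-dihydroxy-2-methyl-4-(2-methylpropanoyl)-4-(3-methylbut-2-en-1-yl)cyclohexan-1-one (epimers at C2 and C3)
Conditions: NaBO3·4H2O (6 equiv), THF/H2O (1:1), rt
Reagents that add atoms: sodium perborate, [Na+].[O-]OB=O
Why: Oxidation of alkyl pinacol boronates by perborate, with 1,2-migration of carbon from boron to oxygen and retention. This mildly basic oxidant is the usual choice for β-boryl ketones because it spares β-hydroxy ketones from dehydration and retro-aldol cleavage.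

Step 8
Reactants: 11 (4R,5S)-3,5-dihydroxy-2-methyl-4-(2-methylpropanoyl)-4-(3-methylbut-2-en-1-yl)cyclohexan-1-one
Product: 12 (4R)-3,5-dihydroxy-2-methyl-4-(2-methylpropanoyl)-4-(3-methylbut-2-en-1-yl)cyclohexa-2,5-dien-1-one (dienol form of the 1,3,5-trione)
Conditions: Dess–Martin periodinane (3 equiv), CH2Cl2, 0 °C → rt
Reagents that add atoms: none
Why: Dess–Martin oxidation of both β-hydroxy ketone units to β-diketones under non-basic conditions; the product should enolize to the stable dienol. The quaternary carbon has no hydrogen and is not touched, so its configuration is kept.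

Step 9
Reactants: 13 phloroglucinol (benzene-1,3,5-triol); 14 isobutyryl chloride (2-methylpropanoyl chloride)
Product: 15 2-methyl-1-(2,4,6-trihydroxyphenyl)propan-1-one
Conditions: AlCl3 (3 equiv), PhNO2, 80 °C; aqueous HCl work-up
Reagents that add atoms: none
Why: Friedel–Crafts C-acylation of phloroglucinol; the first acyl group deactivates the ring, so monoacylation is the expected outcome.

Step 10
Reactants: 15 2-methyl-1-(2,4,6-trihydroxyphenyl)propan-1-one; 2 prenyl bromide
Product: 16 2-methyl-1-[2,4,6-trihydroxy-3-(3-methylbut-2-en-1-yl)phenyl]propan-1-one
Conditions: 2 (1.0 equiv), 10% aq KOH, 0 °C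
Reagents that add atoms: none
Why: C-Prenylation of the phloroglucinolate in water, where solvation of the phenoxide oxygens favours C- over O-alkylation. One equivalent of bromide at 0 °C limits diprenylated by-products, which are separable.

Step 11
Reactants: 16 2-methyl-1-[2,4,6-trihydroxy-3-(3-methylbut-2-en-1-yl)phenyl]propan-1-one
Product: 17 1-{3-[(dimethylamino)methyl]-2,4,6-trihydroxy-5-(3-methylbut-2-en-1-yl)phenyl}-2-methylpropan-1-one
Conditions: CH2=NMe2+ I− (1.05 equiv), Et3N (1.1 equiv), CH2Cl2, 0 °C → rt; used without storage
Reagents that add atoms: Eschenmoser's salt (N,N-dimethylmethyleneiminium iodide), C=[N+](C)C.[I-]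
Why: Mannich aminomethylation of the only free aromatic position with a preformed iminium salt. The electron-rich ring should react at 0 °C, and no formaldehyde is present to bridge two molecules of 16.

Step 12
Reactants: 12 (4R)-3,5-dihydroxy-2-methyl-4-(2-methylpropanoyl)-4-(3-methylbut-2-en-1-yl)cyclohexa-2,5-dien-1-one; 17 1-{3-[(dimethylamino)methyl]-2,4,6-trihydroxy-5-(3-methylbut-2-en-1-yl)phenyl}-2-methylpropan-1-one
Product: 19 CNP0191741.1 in its (4S)-dienol form (full name in the compound list), via ortho-quinone methide 18 (not isolated)
Conditions: 12 (1.1 equiv), 17 (1.0 equiv), AcOH (2 equiv), 1,4-dioxane, 70 °C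
Reagents that add atoms: none
Why: The acidic trione protonates the benzylic amine of 17, loss of dimethylamine gives ortho-quinone methide 18, and the enol carbon C5 of 12 (unsubstituted and least hindered) adds in a Michael reaction, after which ring A rearomatizes. Phenol 17 has no free aromatic carbon and cannot condense with itself at carbon. Acetic acid keeps the liberated amine protonated so that it does not attack the isobutyryl group on the quaternary carbon, whose configuration is untouched.

## Compound list

1 | isobutyrophenone | CC(C)C(=O)c1ccccc1 | starting material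
2 | prenyl bromide | CC(C)=CCBr | starting material
3 | potassium 1-(cyclohexa-2,5-dien-1-ylidene)-2-methylpropan-1-olate | CC(C)C([O-])=C1C=CCC=C1.[K+] | intermediate (not isolated)
4 | 2-methyl-1-[1-(3-methylbut-2-en-1-yl)cyclohexa-2,5-dien-1-yl]propan-1-one | CC(C)C(=O)C1(CC=C(C)C)C=CCC=C1 | intermediate
5 | 4-(2-methylpropanoyl)-4-(3-methylbut-2-en-1-yl)cyclohexa-2,5-dien-1-one | O=C1C=CC(CC=C(C)C)(C(=O)C(C)C)C=C1 | intermediate
6 | bis(pinacolato)diboron | CC1(C)OB(OC1(C)C)B1OC(C)(C)C(C)(C)O1 | starting material
7 | (4R,5S)-4-(2-methylpropanoyl)-4-(3-methylbut-2-en-1-yl)-5-(4,4,5,5-tetramethyl-1,3,2-dioxaborolan-2-yl)cyclohex-2-en-1-one | O=C1C[C@H](B2OC(C)(C)C(C)(C)O2)[C@@](CC=C(C)C)(C(=O)C(C)C)C=C1 | intermediate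
8 | (4R,5S)-2-iodo-4-(2-methylpropanoyl)-4-(3-methylbut-2-en-1-yl)-5-(4,4,5,5-tetramethyl-1,3,2-dioxaborolan-2-yl)cyclohex-2-en-1-one | O=C1C[C@H](B2OC(C)(C)C(C)(C)O2)[C@@](CC=C(C)C)(C(=O)C(C)C)C=C1I | intermediate
9 | (4R,5S)-2-methyl-4-(2-methylpropanoyl)-4-(3-methylbut-2-en-1-yl)-5-(4,4,5,5-tetramethyl-1,3,2-dioxaborolan-2-yl)cyclohex-2-en-1-one | O=C1C[C@H](B2OC(C)(C)C(C)(C)O2)[C@@](CC=C(C)C)(C(=O)C(C)C)C=C1C | intermediate
10 | (4R,5S)-2-methyl-4-(2-methylpropanoyl)-4-(3-methylbut-2-en-1-yl)-3,5-bis(4,4,5,5-tetramethyl-1,3,2-dioxaborolan-2-yl)cyclohexan-1-one, epimers at C2 and C3 | O=C1C[C@H](B2OC(C)(C)C(C)(C)O2)[C@@](CC=C(C)C)(C(=O)C(C)C)C(B2OC(C)(C)C(C)(C)O2)C1C | intermediate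
11 | (4R,5S)-3,5-dihydroxy-2-methyl-4-(2-methylpropanoyl)-4-(3-methylbut-2-en-1-yl)cyclohexan-1-one, epimers at C2 and C3 | O=C1C[C@H](O)[C@@](CC=C(C)C)(C(=O)C(C)C)C(O)C1C | intermediate
12 | (4R)-3,5-dihydroxy-2-methyl-4-(2-methylpropanoyl)-4-(3-methylbut-2-en-1-yl)cyclohexa-2,5-dien-1-one | O=C1C=C(O)[C@@](CC=C(C)C)(C(=O)C(C)C)C(O)=C1C | intermediate
13 | phloroglucinol | Oc1cc(O)cc(O)c1 | starting material
14 | isobutyryl chloride | CC(C)C(=O)Cl | starting material
15 | 2-methyl-1-(2,4,6-trihydroxyphenyl)propan-1-one | CC(C)C(=O)c1c(O)cc(O)cc1O | intermediate
16 | 2-methyl-1-[2,4,6-trihydroxy-3-(3-methylbut-2-en-1-yl)phenyl]propan-1-one | CC(C)=CCc1c(O)cc(O)c(C(=O)C(C)C)c1O | intermediate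
17 | 1-{3-[(dimethylamino)methyl]-2,4,6-trihydroxy-5-(3-methylbut-2-en-1-yl)phenyl}-2-methylpropan-1-one | CC(C)=CCc1c(O)c(CN(C)C)c(O)c(C(=O)C(C)C)c1O | intermediate
18 | 3,5-dihydroxy-6-methylidene-4-(2-methylpropanoyl)-2-(3-methylbut-2-en-1-yl)cyclohexa-2,4-dien-1-one | C=C1C(=O)C(CC=C(C)C)=C(O)C(C(=O)C(C)C)=C1O | intermediate (not isolated)
19 | (4S)-3,5-dihydroxy-6-methyl-4-(2-methylpropanoyl)-4-(3-methylbut-2-en-1-yl)-2-{[2,4,6-trihydroxy-3-(2-methylpropanoyl)-5-(3-methylbut-2-en-1-yl)phenyl]methyl}cyclohexa-2,5-dien-1-one (CNP0191741.1) | CC(C)=CCc1c(O)c(CC2=C(O)[C@@](CC=C(C)C)(C(=O)C(C)C)C(O)=C(C)C2=O)c(O)c(C(=O)C(C)C)c1O | target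

## Step count and risks

Total: 12 steps. Longest linear sequence: 9 steps (steps 1 to 8, then step 12); the ring A branch is steps 9 to 11.

**Step 3 (key step).** Three processes are most likely to go wrong.
- Weak discrimination between the two ring faces, because isobutyryl and prenyl are of similar bulk; this would cost material when the diastereomer of opposite quaternary configuration is removed.
- Alkoxide-induced cleavage of the isobutyryl group from 5, with aromatization.
- Double borylation.

Fallback: it sets out from 5. A base-free desymmetrizing conjugate reduction with an ene-reductase of the old yellow enzyme family (NADPH recycling, phosphate buffer) recognizes the two substituents by shape rather than by bulk alone. It should give (4S)-4-(2-methylpropanoyl)-4-(3-methylbut-2-en-1-yl)cyclohex-2-en-1-one F1. Iodination and methyl coupling as in steps 4 and 5 lead through (4S)-2-iodo-4-(2-methylpropanoyl)-4-(3-methylbut-2-en-1-yl)cyclohex-2-en-1-one F2 to (4S)-2-methyl-4-(2-methylpropanoyl)-4-(3-methylbut-2-en-1-yl)cyclohex-2-en-1-one F3. Dehydrogenation of the saturated flank with IBX gives (4R)-2-methyl-4-(2-methylpropanoyl)-4-(3-methylbut-2-en-1-yl)cyclohexa-2,5-dien-1-one F4, which is chiral because the methyl group is in place. Double conjugate borylation under the conditions of step 6 gives the bis-boronate F5 as a mixture of epimers at its CH centres. Perborate oxidation gives the diol mixture F6, and Dess–Martin oxidation brings the route back at 12.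

**Step 6.** The β-carbon is flanked by the quaternary carbon and the enone carries an α-methyl group, so the addition may be slow and starting enone may persist or be reduced.

Fallback: it sets out from 9. Perborate oxidation gives (4S,5S)-5-hydroxy-2-methyl-4-(2-methylpropanoyl)-4-(3-methylbut-2-en-1-yl)cyclohex-2-en-1-one F7. Nucleophilic epoxidation with t-BuOOH and DBU in CH2Cl2 (anhydrous, to limit retro-aldol cleavage) gives (4R,5S)-2,3-epoxy-5-hydroxy-2-methyl-4-(2-methylpropanoyl)-4-(3-methylbut-2-en-1-yl)cyclohexan-1-one F8, of either epoxide face. SmI2 in THF/MeOH at −78 °C cleaves the α-carbon–oxygen bond and returns the route at 11.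

**Step 12.** The quinone methide may be attacked through C3 or an enol oxygen of 12 instead of C5, and dimethylamine may cleave the isobutyryl group from the triacyl carbon.

Fallback: it sets out from 16 and 12. Vilsmeier formylation of 16 (POCl3, DMF) gives 2,4,6-trihydroxy-3-(2-methylpropanoyl)-5-(3-methylbut-2-en-1-yl)benzaldehyde F9. A three-component reductive alkylation of 12 with F9 (catalytic L-proline, Hantzsch ester, rt) proceeds by Knoevenagel condensation, which is possible only at C5 because C3 has a single hydrogen, followed by hydride transfer. It returns the route at 19.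

**Step 1.** The ketone may be enolized or reduced at the carbonyl before ring reduction, and the dienolate may be protonated instead of alkylated.

Fallback: it sets out from benzoic acid F10 and 2. The well-established Birch reductive alkylation of the acid gives 1-(3-methylbut-2-en-1-yl)cyclohexa-2,5-diene-1-carboxylic acid F11. Oxalyl chloride converts it to 1-(3-methylbut-2-en-1-yl)cyclohexa-2,5-diene-1-carbonyl chloride F12. Acylation of i-PrMgCl with catalytic Fe(acac)3 in THF at −78 °C returns the route at 4.

## Further compounds

F1 | step 3 | (4S)-4-(2-methylpropanoyl)-4-(3-methylbut-2-en-1-yl)cyclohex-2-en-1-one | O=C1CC[C@@](CC=C(C)C)(C(=O)C(C)C)C=C1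
F2 | step 3 | (4S)-2-iodo-4-(2-methylpropanoyl)-4-(3-methylbut-2-en-1-yl)cyclohex-2-en-1-one | O=C1CC[C@@](CC=C(C)C)(C(=O)C(C)C)C=C1I
F3 | step 3 | (4S)-2-methyl-4-(2-methylpropanoyl)-4-(3-methylbut-2-en-1-yl)cyclohex-2-en-1-one | O=C1CC[C@@](CC=C(C)C)(C(=O)C(C)C)C=C1C
F4 | step 3 | (4R)-2-methyl-4-(2-methylpropanoyl)-4-(3-methylbut-2-en-1-yl)cyclohexa-2,5-dien-1-one | O=C1C=C[C@@](CC=C(C)C)(C(=O)C(C)C)C=C1C
F5 | step 3 | (4R)-2-methyl-4-(2-methylpropanoyl)-4-(3-methylbut-2-en-1-yl)-3,5-bis(4,4,5,5-tetramethyl-1,3,2-dioxaborolan-2-yl)cyclohexan-1-one, CH centres undefined | O=C1CC(B2OC(C)(C)C(C)(C)O2)[C@@](CC=C(C)C)(C(=O)C(C)C)C(B2OC(C)(C)C(C)(C)O2)C1C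
F6 | step 3 | (4R)-3,5-dihydroxy-2-methyl-4-(2-methylpropanoyl)-4-(3-methylbut-2-en-1-yl)cyclohexan-1-one, CH centres undefined | O=C1CC(O)[C@@](CC=C(C)C)(C(=O)C(C)C)C(O)C1C
F7 | step 6 | (4S,5S)-5-hydroxy-2-methyl-4-(2-methylpropanoyl)-4-(3-methylbut-2-en-1-yl)cyclohex-2-en-1-one | O=C1C[C@H](O)[C@@](CC=C(C)C)(C(=O)C(C)C)C=C1C
F8 | step 6 | (4R,5S)-2,3-epoxy-5-hydroxy-2-methyl-4-(2-methylpropanoyl)-4-(3-methylbut-2-en-1-yl)cyclohexan-1-one, epoxide face undefined | O=C1C[C@H](O)[C@@](CC=C(C)C)(C(=O)C(C)C)C2OC12C
F9 | step 12 | 2,4,6-trihydroxy-3-(2-methylpropanoyl)-5-(3-methylbut-2-en-1-yl)benzaldehyde | CC(C)=CCc1c(O)c(C=O)c(O)c(C(=O)C(C)C)c1O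
F10 | step 1 | benzoic acid | OC(=O)c1ccccc1
F11 | step 1 | 1-(3-methylbut-2-en-1-yl)cyclohexa-2,5-diene-1-carboxylic acid | OC(=O)C1(CC=C(C)C)C=CCC=C1
F12 | step 1 | 1-(3-methylbut-2-en-1-yl)cyclohexa-2,5-diene-1-carbonyl chloride | ClC(=O)C1(CC=C(C)C)C=CCC=C1
A1 | alternative 1 | 5-methyl-2-methylidenehex-4-enal (2-prenylacrolein) | C=C(CC=C(C)C)C=O
A2 | alternative 1 | (E)-3-(tert-butyldimethylsilyloxy)-N,N-dimethylbuta-1,3-dien-1-amine | CN(C)/C=C/C(=C)O[Si](C)(C)C(C)(C)C
A3 | alternative 1 | (S)-1-(3-methylbut-2-en-1-yl)-4-oxocyclohex-2-ene-1-carbaldehyde | O=C1CC[C@@](CC=C(C)C)(C=O)C=C1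
A4 | alternative 2 | racemic tert-butyl 5-methyl-2-(2-methylpropanoyl)hex-4-enoate | CC(C)C(=O)C(CC=C(C)C)C(=O)OC(C)(C)C
A5 | alternative 2 | pent-1-en-3-one (ethyl vinyl ketone) | CCC(=O)C=C
A6 | alternative 2 | tert-butyl (R)-2-(2-methylpropanoyl)-2-(3-methylbut-2-en-1-yl)-5-oxoheptanoate | CCC(=O)CC[C@@](CC=C(C)C)(C(=O)C(C)C)C(=O)OC(C)(C)C
A7 | alternative 2 | 2-methyl-4-(2-methylpropanoyl)-4-(3-methylbut-2-en-1-yl)cyclohexane-1,3-dione, quaternary configuration as in A6 | CC1C(=O)CC[C@@](CC=C(C)C)(C(=O)C(C)C)C1=O
A8 | alternative 3 | 4-[(S)-but-3-en-2-yloxy]-6-ethyl-3-(2-methylpropanoyl)pyran-2-one | CCC1=CC(O[C@@H](C)C=C)=C(C(=O)C(C)C)C(=O)O1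
A9 | alternative 3 | (R)-3-[(E)-but-2-en-1-yl]-6-ethyl-3-(2-methylpropanoyl)pyran-2,4-dione | CCC1=CC(=O)[C@@](C/C=C/C)(C(=O)C(C)C)C(=O)O1
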